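Cedar and oak make product at nearly the same early rate, 1.08 mM min⁻¹ against 1.11 mM min⁻¹, though oak holds 1.50 times the substrate.

in all of them: gas phase 4.4 mM (held)

| run | substrate | remark | time |
|---|---|---|---|
| cedar | 0.050 M | the very flask that is asked about, followed so far |  |
| oak | 0.075 M | run made earlier |  |
| flask | 0.050 M |  | 5.0 h |

| cedar: time / min | cedar: product / % | oak: time / min | oak: product / % |
|---|---|---|---|
| 12.0 | 25.8 | 10.0 | 14.8 |
| 25.0 | 53.2 | 20.0 | 30.4 |
| 40.0 | 72.0 | 30.0 | 44.8 |
| 50.0 | 76.9 | 60.0 | 65.7 |
| 60.0 | 76.8 | 120 | 64.5 |

(scatter of a reading: 1 percentage point)

- the numbers in the tables scatter by 1 percentage point (one standard deviation)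
- at the start none of the gas phase is in solution

- north-west: doubling the transfer coefficient of the gas phase, all else as stated
- south-west: doubling the saturation concentration of gas phase, all else as stated

1. the product standing at 5.0 h, as a percentage of the substrate charged
2. the change that raises the amount of product at 5.0 h, in percent of the substrate charged most ("none" if none brings more than 2 percentage points) (north-west / south-west / none)
3. amount of product at 5.0 h, in percent of the substrate charged, after south-west

I start with the main step by itself: substrate takes up dissolved gas, and product grows at a steady rate R whatever [substrate] is. At that rate the cedar charge lasts 46.5 min. But cedar stops near 76.8% and oak lower, at 64.5%. This selectivity falls with the charge, so I add a loss of rate 2k[substrate][substrate]. Dividing one rate by the other and integrating from the charge c to empty gives, with x = c/a and a·a = R/2k: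

[product] = a·arctan(x), close to c·3/(1 + 2√(1 + x·x))

Cedar's last two readings average 76.9%, and inverting gives

a = 47.5 mM

This is the crossover concentration, the [substrate] at which loss and product formation run equally fast. Carried to oak, it gives 63.3%, against readings of 65.7% and 64.5%.

Last comes the gas transfer. R follows the gap between saturation and [dissolved gas], and a follows √R. If doubling saturation doubles R, I reckon that a goes to 67.2 mM and the flask to 85.9%. I commit to 76.9% at 5.0 h, since the cedar readings are flat by 50.0 min, and to south-west with the figure just reckoned.

The forecast says 76.9% (75.5% to 78%), names south-west with “south-west is the safer choice”, and gives 85.5% (82% to 89%).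

The flask gives 77.2%. South-west adds 8.6 percentage points, north-west 6.9 points, and south-west reaches 85.8%.

    gas phase ⇌ dissolved gas, rate k1*(csat - [dissolved gas]) (kL = 0.330 min⁻¹)
    substrate + dissolved gas → product (k = 45.0 M⁻¹ min⁻¹)
    2 substrate → homo dimer (k = 0.240 M⁻¹ min⁻¹)

In the flask, homo dimer stands at 22.8%, each one counted as two substrate. Without its step the flask gives 100%, and with instant passage 94.4%, which takes away a part of the loss; the step to homo dimer and the drag of the gas transfer act together. The flask's charge is 1.05 times a. A neighbour flask charged with 0.020 M sits at 0.421 times a, where the formula gives 94.6%. That neighbour holds 7.05% homo dimer and gives 93.0%.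

The readings come from a simulation for an exercise.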